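The ring atoms are numbered C1 (tiglate, next to the isopropyl carbon), C2 (=CH), C3 (=C–CH2OH), C4 (tiglate), C5 (acetate) and C6 (isopropyl). Oxygen at C1 and C4 stands 1,4 across the six-membered ring, flanked by isopropyl and CH2OH. This is a masked hydroquinone, so the ring is first built flat. A Dötz benzannulation joins an alkenyl(methoxy)carbene chromium complex (C4, C3, C2), 3-methylbut-1-yne (C5, C6) and one CO ligand (C1). It forms C4–C5, C6–C1 and C1–C2 in one operation and places all four substituents. Dearomatisation to the quinone monoketal, three reductions, one enolate oxidation and one inversion then set C6, C1, C5 and C4.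

Key step: step 3

Assumption: the facial sense of RuCl2[(R)-binap][(S,S)-dpen] in step 6 is taken from the behaviour of 2-isopropylcyclohexanone; the mirror-image catalyst is equally available.

Step 1
Reactants: 1 2-bromoprop-2-en-1-ol
Product: 2 [(2-bromoprop-2-en-1-yl)oxy](tert-butyl)diphenylsilane
Conditions: TBDPSCl, imidazole, DMF, 0 → 25 °C
Reagents that add atoms: tert-butyl(chloro)diphenylsilane CC(C)(C)[Si](Cl)(c1ccccc1)c1ccccc1
Why: Imidazole-promoted silylation of a primary alcohol; the bulky TBDPS group is chosen because it should resist O-to-C silyl shift in step 2, base in steps 6 and 9, and acid in step 8.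

Step 2
Reactants: 2 [(2-bromoprop-2-en-1-yl)oxy](tert-butyl)diphenylsilane; 3 hexacarbonylchromium Cr(CO)6
Product: 6 pentacarbonyl{1-methoxy-2-[(tert-butyldiphenylsilyloxy)methyl]prop-2-en-1-ylidene}chromium, via alkenyllithium 4 (not isolated), via lithium acylchromate 5 (not isolated)
Conditions: t-BuLi (2 equiv), Et2O, −78 °C; Cr(CO)6, −78 → 0 °C; MeOTf, CH2Cl2, 0 °C
Reagents that add atoms: methyl trifluoromethanesulfonate COS(=O)(=O)C(F)(F)F
Why: Fischer carbene synthesis, in which bromine–lithium exchange, addition of the alkenyllithium to a CO ligand and O-methylation of the acylchromate should give the 2-substituted alkenyl(methoxy)carbene complex.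

Step 3
Reactants: 6 pentacarbonyl{1-methoxy-2-[(tert-butyldiphenylsilyloxy)methyl]prop-2-en-1-ylidene}chromium; 7 3-methylbut-1-yne
Product: 10 5-{[(tert-butyldiphenylsilyl)oxy]methyl}-2-isopropyl-4-methoxyphenol, via chromium dienylketene complex 8 (not isolated), via arene tricarbonylchromium complex 9 (not isolated)
Conditions: 7 (3 equiv), THF (0.05 M), sealed tube, 50 °C; then air, Et2O, 25 °C
Reagents that add atoms: none
Why: Dötz benzannulation of an alkenyl Fischer carbene: loss of one CO ligand lets the alkyne bind and insert into the Cr=C4 bond, which forms C4–C5 and a new chromium vinylcarbene at C6, and CO insertion there gives the chromium-bound dienylketene 8 (C6–C1). The six-membered ring closes by 6π-electrocyclisation of 8, which forms C1–C2, and the cyclohexadienone tautomerises to the phenol complex 9. This is the known reaction type itself, established for 2-substituted alkenyl(methoxy)carbene complexes of chromium and terminal alkynes. No stereocentre is formed. The step needs regiocontrol and chemoselectivity: the alkyne should insert so that its larger, isopropyl-bearing end (C6) lies next to the CO-derived C1 and its CH end (C5) bonds to the carbene carbon C4, and alkenyl complexes in THF favour CO insertion over five-membered-ring products. Air then oxidises zerovalent chromium and frees phenol 10.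

Step 4
Reactants: 10 5-{[(tert-butyldiphenylsilyl)oxy]methyl}-2-isopropyl-4-methoxyphenol
Product: 11 3-{[(tert-butyldiphenylsilyl)oxy]methyl}-6-isopropyl-4,4-dimethoxycyclohexa-2,5-dien-1-one (target numbering)
Conditions: PhI(OAc)2, MeOH, 0 °C
Reagents that add atoms: methanol CO
Why: Oxidative dearomatisation of a 4-methoxyphenol by trivalent iodine, in which methanol adds at the methoxy-bearing para carbon C4 and should give the quinone monoketal with its carbonyl at C1.

Step 5
Reactants: 11 3-{[(tert-butyldiphenylsilyl)oxy]methyl}-6-isopropyl-4,4-dimethoxycyclohexa-2,5-dien-1-one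
Product: 12 racemic 3-{[(tert-butyldiphenylsilyl)oxy]methyl}-6-isopropyl-4,4-dimethoxycyclohex-2-en-1-one
Conditions: [(Ph3P)CuH]6 (0.2 equiv), H2O (5 equiv), toluene, 25 °C
Reagents that add atoms: none
Why: Copper hydride conjugate reduction, in which hydride should go only to the unsubstituted beta carbon C5 because the other beta carbon C3 is fully substituted; C6 forms as a base-labile racemate, which step 6 uses.

Step 6
Reactants: 12 racemic 3-{[(tert-butyldiphenylsilyl)oxy]methyl}-6-isopropyl-4,4-dimethoxycyclohex-2-en-1-one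
Product: 13 (1R,6S)-3-{[(tert-butyldiphenylsilyl)oxy]methyl}-6-isopropyl-4,4-dimethoxycyclohex-2-en-1-ol
Conditions: RuCl2[(R)-binap][(S,S)-dpen] (0.5 mol %), KOt-Bu (10 mol %), H2 (8 atm), i-PrOH, 25 °C
Reagents that add atoms: none
Why: Noyori asymmetric hydrogenation under dynamic kinetic resolution: base racemises C6 through the enolate, and the C=O-selective catalyst should reduce one enantiomer faster from the equatorial side, which sets C1 and C6 together with OH cis to isopropyl.

Step 7
Reactants: 13 (1R,6S)-3-{[(tert-butyldiphenylsilyl)oxy]methyl}-6-isopropyl-4,4-dimethoxycyclohex-2-en-1-ol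
Product: 14 (1R,6S)-3-{[(tert-butyldiphenylsilyl)oxy]methyl}-6-isopropyl-4,4-dimethoxycyclohex-2-en-1-yl (E)-2-methylbut-2-enoate
Conditions: tigloyl chloride, Et3N, DMAP (cat.), CH2Cl2, 0 → 25 °C
Reagents that add atoms: (E)-2-methylbut-2-enoyl chloride C/C=C(\C)C(=O)Cl
Why: DMAP-catalysed acylation at oxygen keeps the C1 configuration, and the basic medium spares the acid-labile allylic ketal.

Step 8
Reactants: 14 (1R,6S)-3-{[(tert-butyldiphenylsilyl)oxy]methyl}-6-isopropyl-4,4-dimethoxycyclohex-2-en-1-yl (E)-2-methylbut-2-enoate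
Product: 15 (1R,6S)-3-{[(tert-butyldiphenylsilyl)oxy]methyl}-6-isopropyl-4-oxocyclohex-2-en-1-yl (E)-2-methylbut-2-enoate
Conditions: PPTS (cat.), acetone–H2O (10:1), 25 °C
Reagents that add atoms: water O
Why: Mild acid-catalysed ketal hydrolysis should unmask the C4 ketone as an enone, now that C1 is sp3 and simple tautomerisation to an arene is blocked.

Step 9
Reactants: 15 (1R,6S)-3-{[(tert-butyldiphenylsilyl)oxy]methyl}-6-isopropyl-4-oxocyclohex-2-en-1-yl (E)-2-methylbut-2-enoate
Product: 18 (1S,5R,6S)-5-acetoxy-3-{[(tert-butyldiphenylsilyl)oxy]methyl}-6-isopropyl-4-oxocyclohex-2-en-1-yl (E)-2-methylbut-2-enoate, via potassium enolate 16 (not isolated), via potassium alkoxide 17 (not isolated)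
Conditions: KN(SiMe3)2, THF, −78 °C; 2-(phenylsulfonyl)-3-phenyloxaziridine, −78 °C; Ac2O, −78 → 0 °C
Reagents that add atoms: 2-(phenylsulfonyl)-3-phenyloxaziridine O=S(=O)(c1ccccc1)N1OC1c1ccccc1; acetic anhydride CC(=O)OC(C)=O
Why: Davis oxidation of the kinetic cross-conjugated enolate, in which the oxaziridine should approach C5 from the face opposite to the C6 isopropyl group and the C1 ester (C5–O trans to isopropyl), and the alkoxide is acetylated in the same flask.

Step 10
Reactants: 18 (1S,5R,6S)-5-acetoxy-3-{[(tert-butyldiphenylsilyl)oxy]methyl}-6-isopropyl-4-oxocyclohex-2-en-1-yl (E)-2-methylbut-2-enoate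
Product: 19 (1S,4R,5R,6S)-5-acetoxy-3-{[(tert-butyldiphenylsilyl)oxy]methyl}-4-hydroxy-6-isopropylcyclohex-2-en-1-yl (E)-2-methylbut-2-enoate
Conditions: NaBH4, CeCl3·7H2O, MeOH, −78 °C
Reagents that add atoms: none
Why: Luche 1,2-reduction, in which hydride should add axially from the face opposite to the pseudoaxial C1 ester and give the equatorial C4 alcohol trans to the C5 acetate.

Step 11
Reactants: 19 (1S,4R,5R,6S)-5-acetoxy-3-{[(tert-butyldiphenylsilyl)oxy]methyl}-4-hydroxy-6-isopropylcyclohex-2-en-1-yl (E)-2-methylbut-2-enoate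
Product: 20 (1S,4S,5R,6S)-5-acetoxy-3-{[(tert-butyldiphenylsilyl)oxy]methyl}-6-isopropylcyclohex-2-ene-1,4-diyl bis[(E)-2-methylbut-2-enoate]
Conditions: tiglic acid, PPh3, DIAD, toluene, 0 → 25 °C
Reagents that add atoms: (E)-2-methylbut-2-enoic acid C/C=C(\C)C(=O)O
Why: Mitsunobu esterification of the allylic alcohol, in which SN2 displacement inverts C4 and installs the second tiglate cis to the C5 acetate in one step.

Step 12
Reactants: 20 (1S,4S,5R,6S)-5-acetoxy-3-{[(tert-butyldiphenylsilyl)oxy]methyl}-6-isopropylcyclohex-2-ene-1,4-diyl bis[(E)-2-methylbut-2-enoate]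
Product: 21 (1S,4S,5R,6S)-5-acetoxy-3-(hydroxymethyl)-6-isopropylcyclohex-2-ene-1,4-diyl bis[(E)-2-methylbut-2-enoate] (target)
Conditions: HF·pyridine, THF, 0 → 25 °C
Reagents that add atoms: none
Why: Fluoride-mediated desilylation in a weakly acidic medium should free the primary alcohol without ester cleavage or acyl migration.

Compound list
1 | 2-bromoprop-2-en-1-ol | OCC(Br)=C | starting material
2 | [(2-bromoprop-2-en-1-yl)oxy](tert-butyl)diphenylsilane | C=C(Br)CO[Si](c1ccccc1)(c1ccccc1)C(C)(C)C | intermediate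
3 | hexacarbonylchromium Cr(CO)6 | O=C=[Cr](=C=O)(=C=O)(=C=O)(=C=O)=C=O | starting material
4 | 3-[(tert-butyldiphenylsilyl)oxy]prop-1-en-2-yllithium | [Li]C(=C)CO[Si](c1ccccc1)(c1ccccc1)C(C)(C)C | intermediate
5 | lithium pentacarbonyl{2-[(tert-butyldiphenylsilyloxy)methyl]acryloyl}chromate | [Li+].[O-]C(C(=C)CO[Si](c1ccccc1)(c1ccccc1)C(C)(C)C)=[Cr](=C=O)(=C=O)(=C=O)(=C=O)=C=O | intermediate
6 | pentacarbonyl{1-methoxy-2-[(tert-butyldiphenylsilyloxy)methyl]prop-2-en-1-ylidene}chromium | COC(C(=C)CO[Si](c1ccccc1)(c1ccccc1)C(C)(C)C)=[Cr](=C=O)(=C=O)(=C=O)(=C=O)=C=O | intermediate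
7 | 3-methylbut-1-yne | C#CC(C)C | starting material
8 | tricarbonylchromium-bound 2-isopropyl-4-methoxy-5-[(tert-butyldiphenylsilyloxy)methyl]hexa-1,3,5-trien-1-one (dienylketene) | O=C=C(C(C)C)C=C(OC)C(=C)CO[Si](c1ccccc1)(c1ccccc1)C(C)(C)C.O=C=[Cr](=C=O)=C=O | intermediate
9 | tricarbonylchromium complex of phenol 10 | COc1cc(C(C)C)c(O)cc1CO[Si](c1ccccc1)(c1ccccc1)C(C)(C)C.O=C=[Cr](=C=O)=C=O | intermediate
10 | 5-{[(tert-butyldiphenylsilyl)oxy]methyl}-2-isopropyl-4-methoxyphenol | COc1cc(C(C)C)c(O)cc1CO[Si](c1ccccc1)(c1ccccc1)C(C)(C)C | intermediate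
11 | 3-{[(tert-butyldiphenylsilyl)oxy]methyl}-6-isopropyl-4,4-dimethoxycyclohexa-2,5-dien-1-one | O=C1C=C(CO[Si](c2ccccc2)(c2ccccc2)C(C)(C)C)C(OC)(OC)C=C1C(C)C | intermediate
12 | racemic 3-{[(tert-butyldiphenylsilyl)oxy]methyl}-6-isopropyl-4,4-dimethoxycyclohex-2-en-1-one | O=C1C=C(CO[Si](c2ccccc2)(c2ccccc2)C(C)(C)C)C(OC)(OC)CC1C(C)C | intermediate
13 | (1R,6S)-3-{[(tert-butyldiphenylsilyl)oxy]methyl}-6-isopropyl-4,4-dimethoxycyclohex-2-en-1-ol | O[C@H]1C=C(CO[Si](c2ccccc2)(c2ccccc2)C(C)(C)C)C(OC)(OC)C[C@H]1C(C)C | intermediate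
14 | (1R,6S)-3-{[(tert-butyldiphenylsilyl)oxy]methyl}-6-isopropyl-4,4-dimethoxycyclohex-2-en-1-yl (E)-2-methylbut-2-enoate | C/C=C(\C)C(=O)O[C@H]1C=C(CO[Si](c2ccccc2)(c2ccccc2)C(C)(C)C)C(OC)(OC)C[C@H]1C(C)C | intermediate
15 | (1R,6S)-3-{[(tert-butyldiphenylsilyl)oxy]methyl}-6-isopropyl-4-oxocyclohex-2-en-1-yl (E)-2-methylbut-2-enoate | C/C=C(\C)C(=O)O[C@H]1C=C(CO[Si](c2ccccc2)(c2ccccc2)C(C)(C)C)C(=O)C[C@H]1C(C)C | intermediate
16 | potassium C4=C5 enolate of 15 | C/C=C(\C)C(=O)O[C@H]1C=C(CO[Si](c2ccccc2)(c2ccccc2)C(C)(C)C)C([O-])=C[C@H]1C(C)C.[K+] | intermediate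
17 | potassium (5R)-alkoxide of the 5-hydroxy ketone | C/C=C(\C)C(=O)O[C@H]1C=C(CO[Si](c2ccccc2)(c2ccccc2)C(C)(C)C)C(=O)[C@H]([O-])[C@H]1C(C)C.[K+] | intermediate
18 | (1S,5R,6S)-5-acetoxy-3-{[(tert-butyldiphenylsilyl)oxy]methyl}-6-isopropyl-4-oxocyclohex-2-en-1-yl (E)-2-methylbut-2-enoate | C/C=C(\C)C(=O)O[C@H]1C=C(CO[Si](c2ccccc2)(c2ccccc2)C(C)(C)C)C(=O)[C@H](OC(C)=O)[C@H]1C(C)C | intermediate
19 | (1S,4R,5R,6S)-5-acetoxy-3-{[(tert-butyldiphenylsilyl)oxy]methyl}-4-hydroxy-6-isopropylcyclohex-2-en-1-yl (E)-2-methylbut-2-enoate | C/C=C(\C)C(=O)O[C@H]1C=C(CO[Si](c2ccccc2)(c2ccccc2)C(C)(C)C)[C@@H](O)[C@H](OC(C)=O)[C@H]1C(C)C | intermediate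
20 | (1S,4S,5R,6S)-5-acetoxy-3-{[(tert-butyldiphenylsilyl)oxy]methyl}-6-isopropylcyclohex-2-ene-1,4-diyl bis[(E)-2-methylbut-2-enoate] | C/C=C(\C)C(=O)O[C@H]1C=C(CO[Si](c2ccccc2)(c2ccccc2)C(C)(C)C)[C@H](OC(=O)/C(C)=C/C)[C@H](OC(C)=O)[C@H]1C(C)C | intermediate
21 | (1S,4S,5R,6S)-5-acetoxy-3-(hydroxymethyl)-6-isopropylcyclohex-2-ene-1,4-diyl bis[(E)-2-methylbut-2-enoate] | C/C=C(\C)C(=O)O[C@H]1C=C(CO)[C@H](OC(=O)/C(C)=C/C)[C@H](OC(C)=O)[C@H]1C(C)C | target

Total step count: 12
Longest linear sequence: 12 steps (1 → 21)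

Steps most likely to fail

Step 6 (dynamic kinetic hydrogenation). Racemisation at C6 may be slower than hydrogenation, or the catalyst may tell the two enantiomers of the enone apart poorly, so that enantiomeric purity erodes. The base may also degrade the enone. The fallback sets out from 12. Reduction by LiBH(s-Bu)3 (THF, −78 °C, equatorial attack) should give the racemic cis-alcohol, that is 13 together with its mirror image, the (1S,6R)-alcohol F1. Acylation by vinyl acetate over Burkholderia cepacia lipase in MTBE should convert the faster-reacting mirror image into the (1S,6R)-acetate F2, as the empirical size rule for lipase acylation of secondary alcohols predicts. Unreacted 13 is separated by chromatography, and the route is rejoined at 13.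

Step 11 (Mitsunobu inversion). The activated allylic alcohol may eliminate toward an arene. Carboxylate may attack C2 in an SN2′ sense. The C5 acetate may participate, so that inversion is lost or the acyl groups are scrambled. The fallback sets out from 18. A reagent-controlled CBS reduction ((S)-2-methyl-CBS-oxazaborolidine, catecholborane, toluene, −78 °C, with the C3-substituted alkenyl side acting as the large group) should deliver hydride to the other face and give the (4S)-alcohol F3. Acylation with retention by tigloyl chloride, Et3N and DMAP in CH2Cl2 at 0 °C then rejoins the route at 20.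

Step 9 (enolate oxidation and acetylation). The strongly basic enolate of a 4-acyloxy enone may lose tiglic acid and aromatise. It may take up the C1 acyl group intramolecularly, or add to the sulfonimine by-product. The fallback sets out from 15. Direct alpha-prime acetoxylation by Mn(OAc)3·2H2O in benzene at reflux works through the enol without strong base, should place the acetate on the face opposite to isopropyl, and rejoins the route at 18.

Further compounds
F1 | step 6 | (1S,6R)-3-{[(tert-butyldiphenylsilyl)oxy]methyl}-6-isopropyl-4,4-dimethoxycyclohex-2-en-1-ol | O[C@@H]1C=C(CO[Si](c2ccccc2)(c2ccccc2)C(C)(C)C)C(OC)(OC)C[C@@H]1C(C)C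
F2 | step 6 | (1S,6R)-3-{[(tert-butyldiphenylsilyl)oxy]methyl}-6-isopropyl-4,4-dimethoxycyclohex-2-en-1-yl acetate | CC(=O)O[C@@H]1C=C(CO[Si](c2ccccc2)(c2ccccc2)C(C)(C)C)C(OC)(OC)C[C@@H]1C(C)C
F3 | step 11 | (1S,4S,5R,6S)-5-acetoxy-3-{[(tert-butyldiphenylsilyl)oxy]methyl}-4-hydroxy-6-isopropylcyclohex-2-en-1-yl (E)-2-methylbut-2-enoate | C/C=C(\C)C(=O)O[C@H]1C=C(CO[Si](c2ccccc2)(c2ccccc2)C(C)(C)C)[C@H](O)[C@H](OC(C)=O)[C@H]1C(C)C
F0 | step 9 | none | none
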